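**Retrosynthetic overview**
1. No ring is built: rings A, C and B are bought intact as quercetin 1; only O-substituent bonds are adjusted.
2. Key disconnection (C–O): the 3'-O–CH3 bond, made first from 1 with diphenylborinic anhydride 2 as a template and iodomethane 3, through boron complexes 4 and 5, to give isorhamnetin 6.
3. Second disconnection (O–S): the 7-O–sulfate bond, made from 6 and 2,2,2-trichloroethyl chlorosulfate 7 as the neutral, chromatographable diester 8.
4. Last operation: reductive removal of the trichloroethyl group of 8 to give the target 9.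

Assumption: the target has no stereocentre (it is achiral), so the SMILES given is the only stereoisomer; the sulfate is taken as the free hydrogen sulfate as drawn, obtained by acidic ion exchange in the last step (it keeps best as its ammonium or potassium salt).

**Step 1**
Reactants: 1 quercetin (dried commercial dihydrate); 2 diphenylborinic anhydride; 3 iodomethane
Product: 6 isorhamnetin (3'-O-methylquercetin), via quercetin bis(diphenylboron) ate complex 4 (not isolated), via boron-bound isorhamnetin 5 (not isolated)
Conditions: 2 (1.1 equiv), 4 Å MS, MeCN–THF 3:1, rt, 1 h; iPr2NEt (1.0 equiv), 3 (1.5 equiv), 40 °C, Ar; then 1 M HCl, THF–H2O, rt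
Reagents that add atoms: iodomethane, CI
Why: Proposed new method: a borinate-templated, site-selective O-methylation of an unprotected flavonoid catechol — Ph2B binds 1 at its two chelating sites, as a neutral 3-O/4-C=O chelate that masks the 3-OH and as a tetracoordinate anionic catechol borinate (4) that is the most acidic proton-donor system present, so one equivalent of iPr2NEt in MeCN puts the only negative charge there and leaves 7-OH and 5-OH protonated; within the borinate the 3'-oxygen (meta to the electron-poor pyranone) carries more electron density than the 4'-oxygen (para, conjugated to the C4 carbonyl) and attacks MeI in an SN2 step to give 5, which is neutral and is not methylated again because the base is spent; the closest known chemistry is diarylborinic acid-mediated regioselective O-alkylation of cis-1,2-diols in carbohydrates through tetracoordinate borinates, together with the 3-O-selective alkylation of 3,4-dihydroxybenzaldehyde dianions, neither of which has been shown on a flavonoid catechol bearing a free 7-OH.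

**Step 2**
Reactants: 6 isorhamnetin; 7 2,2,2-trichloroethyl chlorosulfate
Product: 8 2,2,2-trichloroethyl ester of the target
Conditions: 7 (1.05 equiv), iPr2NEt (1.05 equiv), DMAP (0.1 equiv), THF, −20 to 0 °C; silica chromatography
Reagents that add atoms: 2,2,2-trichloroethyl chlorosulfate, ClS(=O)(=O)OCC(Cl)(Cl)Cl
Why: O-sulfonylation of a phenoxide by a protected chlorosulfate (sulfuric diester formation) — with one equivalent of tertiary amine only the most acidic 7-OH (a vinylogous acid, para to the C4 carbonyl) is ionised, whereas 4'-OH is less acidic and flanked by the new OMe, 3-OH is less acidic and hydrogen-bonded and 5-OH is chelated, and the neutral diester allows minor regioisomers to be removed on silica.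

**Step 3**
Reactants: 8 2,2,2-trichloroethyl ester of the target
Product: 9 target
Conditions: 10% Pd/C, HCO2NH4 (6 equiv), MeOH, rt; filter; Dowex 50W (H+ form), H2O, 0 °C; freeze-dry
Reagents that add atoms: none
Why: reductive β-elimination (transfer hydrogenolysis) of the 2,2,2-trichloroethyl ester — zerovalent palladium inserts into a C–Cl bond and the sulfate monoester leaves with loss of 1,1-dichloroethene under neutral conditions that leave the aryl sulfate, the flavonol and the methyl ether untouched.

**Compound list**
1 | quercetin, 2-(3,4-dihydroxyphenyl)-3,5,7-trihydroxy-4H-chromen-4-one (achiral) | O=c1c(O)c(-c2ccc(O)c(O)c2)oc2cc(O)cc(O)c12 | starting material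
2 | diphenylborinic anhydride, oxybis(diphenylborane) (achiral) | c1ccccc1B(c1ccccc1)OB(c1ccccc1)c1ccccc1 | starting material
3 | iodomethane | CI | starting material
4 | quercetin bis(diphenylboron) ate complex: neutral Ph2B chelate bridging 3-O and the 4-carbonyl oxygen, plus anionic spiro 3',4'-O,O-diphenylborate, N,N-diisopropylethylammonium salt (achiral) | [B-]1(c5ccccc5)(c5ccccc5)Oc5ccc(-c2oc3cc(O)cc(O)c3c7=[O+][B-](c6ccccc6)(c6ccccc6)Oc27)cc5O1.CC[NH+](C(C)C)C(C)C | intermediate
5 | boron-bound isorhamnetin: 3'-O-methyl ether carrying the 3-O/4-carbonyl Ph2B chelate and a 4'-O-diphenylborinic ester (achiral) | COc4cc(-c2oc3cc(O)cc(O)c3c7=[O+][B-](c5ccccc5)(c5ccccc5)Oc27)ccc4OB(c5ccccc5)c5ccccc5 | intermediate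
6 | isorhamnetin, 3,5,7-trihydroxy-2-(4-hydroxy-3-methoxyphenyl)-4H-chromen-4-one (achiral) | COc1cc(-c2oc3cc(O)cc(O)c3c(=O)c2O)ccc1O | intermediate
7 | 2,2,2-trichloroethyl chlorosulfate | ClS(=O)(=O)OCC(Cl)(Cl)Cl | starting material
8 | 3,5-dihydroxy-2-(4-hydroxy-3-methoxyphenyl)-4-oxo-4H-chromen-7-yl 2,2,2-trichloroethyl sulfate (achiral) | COc1cc(-c2oc3cc(OS(=O)(=O)OCC(Cl)(Cl)Cl)cc(O)c3c(=O)c2O)ccc1O | intermediate
9 | 3,5-dihydroxy-2-(4-hydroxy-3-methoxyphenyl)-4-oxo-4H-chromen-7-yl hydrogen sulfate (achiral) | COc1cc(-c2oc3cc(OS(=O)(=O)O)cc(O)c3c(=O)c2O)ccc1O | target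

**Step count and risk**
Total steps: 3. Longest linear sequence: 3. The protected sulfate costs one step over direct sulfation, but it gives a neutral intermediate from which regioisomers can be separated on silica before the ionic product is released.

Steps most likely to fail, in order: step 1, step 2, step 3.

Step 1 (the proposed new methylation). Likely failure modes are 7-O- or 4'-O-methylation, double methylation, or a sluggish reaction of the borinate with MeI. The fallback is the known protecting-group hemisynthesis; it sets out from 1 and comes back at 6. Quercetin 1 is heated with dichlorodiphenylmethane in diphenyl ether at 175 °C to give 3',4'-O-diphenylmethylenequercetin F1. Benzyl bromide (2.2 equiv) and K2CO3 in DMF give 3,7-di-O-benzyl-3',4'-O-diphenylmethylenequercetin F2. Refluxing AcOH–H2O 4:1 removes the ketal to give 3,7-di-O-benzylquercetin F3. Benzyl bromide (1.1 equiv) and K2CO3 in DMF alkylate the more acidic 4'-OH to give 3,7,4'-tri-O-benzylquercetin F4. MeI and K2CO3 in DMF methylate the remaining 3'-OH (the chelated 5-OH stays free) to give 3,7,4'-tri-O-benzyl-3'-O-methylquercetin F5. Hydrogenolysis (H2, 10% Pd/C, THF–MeOH) then gives 6.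

Step 2 (regioselective 7-O-sulfonylation). The likely failure is competing reaction at 4'-OH or 3-OH, or bis-sulfonylation. The fallback blocks every other hydroxyl instead of relying on acidity; it sets out from 6 and comes back at 9, bypassing 8 and step 3. Isorhamnetin 6 is peracetylated (Ac2O, pyridine, DMAP) to 3,5,7,4'-tetra-O-acetylisorhamnetin F6. Thiophenol and imidazole in NMP at 0 °C remove only the 7-O-acetyl group to give 3,5,4'-tri-O-acetylisorhamnetin F7. SO3·pyridine in pyridine sulfates the single free hydroxyl to give the target's 3,5,4'-tri-O-acetyl derivative F8. K2CO3 in MeOH at 0 °C removes the acetates, and acidic ion exchange as in step 3 gives 9.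

Step 3 (unmasking and isolation). Likely failure modes are partial reduction of the flavonol, catalyst poisoning, or loss of sulfate while the free acid is isolated. The fallback avoids both the protecting group and the reduction; it sets out from 6 and comes back at 9. Isorhamnetin 6 is sulfated directly with Bu4NHSO4 (1.5 equiv) and dicyclohexylcarbodiimide in pyridine at 4 °C, a method under which flavonol hydroxyls are sulfated stepwise with the 7-position first. The 7-monosulfate is separated on Sephadex LH-20 and converted to 9 by ion exchange. This fallback makes no compound outside the list (none F0).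

**Further compounds**
F1 | step 1 | 3',4'-O-diphenylmethylenequercetin | O=c1c(O)c(-c2ccc3OC(c4ccccc4)(c4ccccc4)Oc3c2)oc2cc(O)cc(O)c12
F2 | step 1 | 3,7-di-O-benzyl-3',4'-O-diphenylmethylenequercetin | O=c1c(OCc2ccccc2)c(-c2ccc3OC(c4ccccc4)(c4ccccc4)Oc3c2)oc2cc(OCc3ccccc3)cc(O)c12
F3 | step 1 | 3,7-di-O-benzylquercetin | O=c1c(OCc2ccccc2)c(-c2ccc(O)c(O)c2)oc2cc(OCc3ccccc3)cc(O)c12
F4 | step 1 | 3,7,4'-tri-O-benzylquercetin | O=c1c(OCc2ccccc2)c(-c2ccc(OCc3ccccc3)c(O)c2)oc2cc(OCc3ccccc3)cc(O)c12
F5 | step 1 | 3,7,4'-tri-O-benzyl-3'-O-methylquercetin | COc1cc(-c2oc3cc(OCc4ccccc4)cc(O)c3c(=O)c2OCc2ccccc2)ccc1OCc1ccccc1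
F6 | step 2 | 3,5,7,4'-tetra-O-acetylisorhamnetin | COc1cc(-c2oc3cc(OC(C)=O)cc(OC(C)=O)c3c(=O)c2OC(C)=O)ccc1OC(C)=O
F7 | step 2 | 3,5,4'-tri-O-acetylisorhamnetin | COc1cc(-c2oc3cc(O)cc(OC(C)=O)c3c(=O)c2OC(C)=O)ccc1OC(C)=O
F8 | step 2 | 3,5,4'-tri-O-acetyl derivative of the target | COc1cc(-c2oc3cc(OS(=O)(=O)O)cc(OC(C)=O)c3c(=O)c2OC(C)=O)ccc1OC(C)=O
F0 | step 3 | none | none
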